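The guaiacyl-bearing tetrahydrofuran ring of the furofuran holds a C–O–C unit (ArCH–O–CH2) bonded to the two bridgehead carbons. It is read as a non-stabilised carbonyl ylide, and the bridgeheads as the C3=C4 alkene of a chiral butenolide. A single [3+2] cycloaddition of the ylide, released by fluoride from an α-chloro silylmethyl ether, onto (5R)-5-(l-menthyloxy)furan-2(5H)-one closes that ring, forms both C–C bonds and sets three stereocentres. The lactone–acetal ring is then reshaped into a lactone that accepts the syringyl aryllithium, which already carries the Evans-aldol-derived threo side chain; ionic hydrogenation fixes this aryl group endo.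

Key step: step 2

Assumption: O-benzylvanillin, (trimethylsilyl)methanol, (5R)-5-(l-menthyloxy)furan-2(5H)-one, 4-bromo-2,6-dimethoxyphenol, (S)-4-benzyl-3-(chloroacetyl)oxazolidin-2-one and O-benzylsyringaldehyde are taken as commercial; the racemic chloro-bearing carbon of the α-chloro ether and the labile hemiketal carbon are written without a stereodescriptor.

Step 1
Reactants: 1 4-(benzyloxy)-3-methoxybenzaldehyde; 2 (trimethylsilyl)methanol
Product: 3 1-(benzyloxy)-4-{bis[(trimethylsilyl)methoxy]methyl}-2-methoxybenzene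
Conditions: 2 (2.5 equiv), PPTS (cat.), benzene, reflux, Dean–Stark
Reagents that add atoms: none
Why: Acid-catalysed acetalisation of an aryl aldehyde with azeotropic removal of water should give the bis(silylmethyl) acetal, which stores the C–O–C unit together with its silyl trigger.

Step 2
Reactants: 3 1-(benzyloxy)-4-{bis[(trimethylsilyl)methoxy]methyl}-2-methoxybenzene; 4 (5R)-5-{[(1R,2S,5R)-5-methyl-2-(propan-2-yl)cyclohexyl]oxy}furan-2(5H)-one
Product: 7 (3R,3aS,6R,6aR)-6-[4-(benzyloxy)-3-methoxyphenyl]-3-{[(1R,2S,5R)-5-methyl-2-(propan-2-yl)cyclohexyl]oxy}tetrahydro-1H-furo[3,4-c]furan-1-one, via α-chloro ether 5 (not isolated), via carbonyl ylide 6 (not isolated)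
Conditions: AcCl (1.05 equiv), ZnCl2 (cat.), CH2Cl2, 0 °C to rt, concentrate; then slow addition to 4 and CsF (3 equiv), MeCN, rt
Reagents that add atoms: none
Why: Acetyl chloride converts the acetal into the α-chloro ether, which ionises to an aryl-stabilised oxocarbenium ion, and fluoride then removes the silyl group (1,3-elimination) to release the carbonyl ylide ArCH=O(+)–CH2(−), which adds suprafacially across C3=C4 of the butenolide in a concerted 1,3-dipolar [3+2] cycloaddition. The closest known reaction type is the fluoride-induced 1,3-elimination of α-chloroalkyl silylmethyl ethers to non-stabilised carbonyl ylides with their cycloaddition to electron-poor alkenes, combined with the established 1,3-dipolar cycloadditions of 5-menthyloxybutenolides. The tetrahydrofuran ring is closed by an intermolecular [π4s+π2s] cycloaddition, so the ring fusion is cis by necessity. The two bridgehead centres should be set by approach of the dipole to the face anti to the menthyloxy group on the acetal carbon, and the benzylic centre by the exo transition state in which the aryl group of the anti-configured ylide points away from the lactone ring. The step needs regioselectivity (CH2 terminus to C4, ArCH terminus to C3), which should be secured because the electron-rich aryl group holds the positive charge on its own carbon and leaves the unsubstituted terminus nucleophilic, matching the β-carbon of the unsaturated lactone. Any regio- or endo-isomers are diastereomers of 7 and are removed by chromatography.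

Step 3
Reactants: 7 (3R,3aS,6R,6aR)-6-[4-(benzyloxy)-3-methoxyphenyl]-3-(l-menthyloxy)tetrahydro-1H-furo[3,4-c]furan-1-one
Product: 8 {(2R,3S,4R)-2-[4-(benzyloxy)-3-methoxyphenyl]oxolane-3,4-diyl}dimethanol
Conditions: LiAlH4 (2.5 equiv), THF, 0 °C to rt; Fieser work-up
Reagents that add atoms: none
Why: Hydride reduction of the γ-alkoxy lactone (pseudo-ester) should open it to the 1,4-diol with loss of menthol, the intermediate aldehyde being reduced faster than it can epimerise, so the three ring stereocentres stay untouched.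

Step 4
Reactants: 8 {(2R,3S,4R)-2-[4-(benzyloxy)-3-methoxyphenyl]oxolane-3,4-diyl}dimethanol
Product: 9 (3aS,4R,6aS)-4-[4-(benzyloxy)-3-methoxyphenyl]tetrahydro-1H-furo[3,4-c]furan-1-one
Conditions: TEMPO (0.2 equiv), PhI(OAc)2 (2.5 equiv), CH2Cl2, rt
Reagents that add atoms: none
Why: In this TEMPO/PhI(OAc)2 oxidative lactonisation the oxoammonium ion should attack the less hindered hydroxymethyl group (on C4, remote from the aryl-bearing C2) first, and the resulting lactol is oxidised on to the lactone whose carbonyl sits on that carbon.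

Step 5
Reactants: 10 4-bromo-2,6-dimethoxyphenol; 11 (4S)-4-benzyl-3-(chloroacetyl)-1,3-oxazolidin-2-one
Product: 12 (4S)-4-benzyl-3-[(4-bromo-2,6-dimethoxyphenoxy)acetyl]-1,3-oxazolidin-2-one
Conditions: K2CO3 (1.5 equiv), NaI (0.1 equiv), acetone, 40 °C
Reagents that add atoms: none
Why: Williamson ether synthesis at the highly SN2-reactive α-halo imide (Finkelstein-assisted) should outrun acyl transfer to the hindered 2,6-dimethoxyphenoxide.

Step 6
Reactants: 12 (4S)-4-benzyl-3-[(4-bromo-2,6-dimethoxyphenoxy)acetyl]-1,3-oxazolidin-2-one; 13 4-(benzyloxy)-3,5-dimethoxybenzaldehyde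
Product: 15 (4S)-4-benzyl-3-[(2S,3R)-3-[4-(benzyloxy)-3,5-dimethoxyphenyl]-2-(4-bromo-2,6-dimethoxyphenoxy)-3-hydroxypropanoyl]-1,3-oxazolidin-2-one, via boron enolate 14 (not isolated)
Conditions: Bu2BOTf (1.1 equiv), iPr2NEt (1.3 equiv), CH2Cl2, −78 to 0 °C; then 13, −78 to 0 °C; pH 7 buffer, MeOH, 30% H2O2, 0 °C
Reagents that add atoms: none
Why: Evans syn-aldol reaction of the (Z)-boron glycolate enolate through a Zimmerman–Traxler chair, with the benzyl group of the auxiliary shielding one enolate face, should set both side-chain centres in the syn (threo) relationship with the absolute sense needed.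

Step 7
Reactants: 15 (4S)-4-benzyl-3-[(2S,3R)-3-[4-(benzyloxy)-3,5-dimethoxyphenyl]-2-(4-bromo-2,6-dimethoxyphenoxy)-3-hydroxypropanoyl]-1,3-oxazolidin-2-one
Product: 16 (1R,2R)-1-[4-(benzyloxy)-3,5-dimethoxyphenyl]-2-(4-bromo-2,6-dimethoxyphenoxy)propane-1,3-diol
Conditions: LiBH4 (2 equiv), MeOH (2 equiv), THF, 0 °C
Reagents that add atoms: none
Why: Reductive cleavage of the N-acyl oxazolidinone with LiBH4 should give the primary alcohol and release the auxiliary without touching the aryl bromide or either stereocentre.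

Step 8
Reactants: 16 (1R,2R)-1-[4-(benzyloxy)-3,5-dimethoxyphenyl]-2-(4-bromo-2,6-dimethoxyphenoxy)propane-1,3-diol
Product: 17 5-bromo-2-{[(1R,2R)-1-[4-(benzyloxy)-3,5-dimethoxyphenyl]-1,3-bis{[tert-butyl(dimethyl)silyl]oxy}propan-2-yl]oxy}-1,3-dimethoxybenzene
Conditions: TBSOTf (2.4 equiv), 2,6-lutidine (3 equiv), CH2Cl2, 0 °C to rt
Reagents that add atoms: tert-butyldimethylsilyl trifluoromethanesulfonate, CC(C)(C)[Si](C)(C)OS(=O)(=O)C(F)(F)F
Why: Silylation with the triflate should cap both the primary and the hindered benzylic hydroxyl group as weakly Lewis-basic silyl ethers that tolerate the aryllithium and the later Lewis acid.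

Step 9
Reactants: 17 5-bromo-2-{[(1R,2R)-1-[4-(benzyloxy)-3,5-dimethoxyphenyl]-1,3-bis{[tert-butyl(dimethyl)silyl]oxy}propan-2-yl]oxy}-1,3-dimethoxybenzene; 9 (3aS,4R,6aS)-4-[4-(benzyloxy)-3-methoxyphenyl]tetrahydro-1H-furo[3,4-c]furan-1-one
Product: 19 (3aS,4R,6aS)-4-[4-(benzyloxy)-3-methoxyphenyl]-1-(4-{[(1R,2R)-1-[4-(benzyloxy)-3,5-dimethoxyphenyl]-1,3-bis{[tert-butyl(dimethyl)silyl]oxy}propan-2-yl]oxy}-3,5-dimethoxyphenyl)tetrahydro-1H-furo[3,4-c]furan-1-ol (hemiketal, in equilibrium with its open hydroxy ketone), via aryllithium 18 (not isolated)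
Conditions: n-BuLi (1.05 equiv), THF, −78 °C; then 9 (0.9 equiv), THF, −78 °C; H2O quench
Reagents that add atoms: none
Why: Bromine–lithium exchange followed by 1,2-addition of the aryllithium to the γ-lactone at −78 °C should stop at the hemiketal stage because the tetrahedral adduct does not collapse at this temperature.

Step 10
Reactants: 19 hemiketal from step 9
Product: 20 5-[(1S,3aS,4R,6aS)-4-[4-(benzyloxy)-3-methoxyphenyl]tetrahydro-1H,3H-furo[3,4-c]furan-1-yl]-2-{[(1R,2R)-1-[4-(benzyloxy)-3,5-dimethoxyphenyl]-1,3-bis{[tert-butyl(dimethyl)silyl]oxy}propan-2-yl]oxy}-1,3-dimethoxybenzene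
Conditions: Et3SiH (3 equiv), BF3·OEt2 (1.5 equiv), CH2Cl2, −78 °C; Et3N then NaHCO3 quench at −78 °C
Reagents that add atoms: none
Why: In this ionic hydrogenation BF3 should ionise the hemiketal to the aryl-stabilised cyclic oxocarbenium ion and Et3SiH should deliver hydride to the convex (exo) face of the cis-fused bicycle, which places the syringyl aryl group endo, while the low temperature keeps the other benzylic C–O bonds intact.

Step 11
Reactants: 20 bis-silyl ether from step 10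
Product: 21 (1R,2R)-1-[4-(benzyloxy)-3,5-dimethoxyphenyl]-2-{4-[(1S,3aS,4R,6aS)-4-[4-(benzyloxy)-3-methoxyphenyl]tetrahydro-1H,3H-furo[3,4-c]furan-1-yl]-2,6-dimethoxyphenoxy}propane-1,3-diol
Conditions: TBAF (3 equiv), THF, 0 °C to rt
Reagents that add atoms: none
Why: Fluoride-mediated desilylation should free both hydroxyl groups under non-acidic conditions that cannot epimerise the benzylic centres.

Step 12
Reactants: 21 dibenzyl ether from step 11
Product: 22 (1R,2R)-1-(4-hydroxy-3,5-dimethoxyphenyl)-2-{4-[(1S,3aS,4R,6aS)-4-(4-hydroxy-3-methoxyphenyl)tetrahydro-1H,3H-furo[3,4-c]furan-1-yl]-2,6-dimethoxyphenoxy}propane-1,3-diol (target)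
Conditions: H2 (1 atm), 10% Pd/C, EtOAc–EtOH, rt, stopped as soon as both benzyl groups are gone
Reagents that add atoms: none
Why: Hydrogenolysis of aryl benzyl ethers under neutral conditions should be much faster than cleavage of the dialkyl benzylic ethers of the furofuran or of the benzylic alcohol, so the two phenols are released selectively.

Compound list
1 | 4-(benzyloxy)-3-methoxybenzaldehyde | O=Cc1ccc(OCc2ccccc2)c(OC)c1 | starting material
2 | (trimethylsilyl)methanol | OC[Si](C)(C)C | starting material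
3 | 1-(benzyloxy)-4-{bis[(trimethylsilyl)methoxy]methyl}-2-methoxybenzene | COc1cc(C(OC[Si](C)(C)C)OC[Si](C)(C)C)ccc1OCc1ccccc1 | intermediate
4 | (5R)-5-{[(1R,2S,5R)-5-methyl-2-(propan-2-yl)cyclohexyl]oxy}furan-2(5H)-one | O=C1C=C[C@H](O[C@@H]2C[C@H](C)CC[C@H]2C(C)C)O1 | starting material
5 | 1-(benzyloxy)-4-{chloro[(trimethylsilyl)methoxy]methyl}-2-methoxybenzene (racemic, not isolated) | COc1cc(C(Cl)OC[Si](C)(C)C)ccc1OCc1ccccc1 | intermediate
6 | carbonyl ylide [4-(benzyloxy)-3-methoxybenzylidene]oxonium methylide (not isolated) | COc1cc(C=[O+][CH2-])ccc1OCc1ccccc1 | intermediate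
7 | (3R,3aS,6R,6aR)-6-[4-(benzyloxy)-3-methoxyphenyl]-3-(l-menthyloxy)tetrahydro-1H-furo[3,4-c]furan-1-one | COc1cc([C@@H]2OC[C@@H]3[C@H]2C(=O)O[C@H]3O[C@@H]4C[C@H](C)CC[C@H]4C(C)C)ccc1OCc1ccccc1 | intermediate
8 | {(2R,3S,4R)-2-[4-(benzyloxy)-3-methoxyphenyl]oxolane-3,4-diyl}dimethanol | COc1cc([C@@H]2OC[C@@H](CO)[C@H]2CO)ccc1OCc1ccccc1 | intermediate
9 | (3aS,4R,6aS)-4-[4-(benzyloxy)-3-methoxyphenyl]tetrahydro-1H-furo[3,4-c]furan-1-one | COc1cc([C@@H]2OC[C@@H]3[C@H]2COC3=O)ccc1OCc1ccccc1 | intermediate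
10 | 4-bromo-2,6-dimethoxyphenol | COc1cc(Br)cc(OC)c1O | starting material
11 | (4S)-4-benzyl-3-(chloroacetyl)-1,3-oxazolidin-2-one | ClCC(=O)N1[C@@H](Cc2ccccc2)COC1=O | starting material
12 | (4S)-4-benzyl-3-[(4-bromo-2,6-dimethoxyphenoxy)acetyl]-1,3-oxazolidin-2-one | COc1cc(Br)cc(OC)c1OCC(=O)N1[C@@H](Cc2ccccc2)COC1=O | intermediate
13 | 4-(benzyloxy)-3,5-dimethoxybenzaldehyde | COc1cc(C=O)cc(OC)c1OCc1ccccc1 | starting material
14 | (Z)-dibutylboron enolate of 12 (not isolated) | CCCCB(CCCC)O/C(=C\Oc1c(OC)cc(Br)cc1OC)N1[C@@H](Cc2ccccc2)COC1=O | intermediate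
15 | (4S)-4-benzyl-3-[(2S,3R)-3-[4-(benzyloxy)-3,5-dimethoxyphenyl]-2-(4-bromo-2,6-dimethoxyphenoxy)-3-hydroxypropanoyl]-1,3-oxazolidin-2-one | COc1cc(Br)cc(OC)c1O[C@H](C(=O)N1[C@@H](Cc2ccccc2)COC1=O)[C@H](O)c1cc(OC)c(OCc2ccccc2)c(OC)c1 | intermediate
16 | (1R,2R)-1-[4-(benzyloxy)-3,5-dimethoxyphenyl]-2-(4-bromo-2,6-dimethoxyphenoxy)propane-1,3-diol | COc1cc(Br)cc(OC)c1O[C@H](CO)[C@H](O)c1cc(OC)c(OCc2ccccc2)c(OC)c1 | intermediate
17 | 5-bromo-2-{[(1R,2R)-1-[4-(benzyloxy)-3,5-dimethoxyphenyl]-1,3-bis{[tert-butyl(dimethyl)silyl]oxy}propan-2-yl]oxy}-1,3-dimethoxybenzene | COc1cc(Br)cc(OC)c1O[C@H](CO[Si](C)(C)C(C)(C)C)[C@H](O[Si](C)(C)C(C)(C)C)c1cc(OC)c(OCc2ccccc2)c(OC)c1 | intermediate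
18 | aryllithium from 17 (lithium in place of bromine, not isolated) | [Li]c1cc(OC)c(O[C@H](CO[Si](C)(C)C(C)(C)C)[C@H](O[Si](C)(C)C(C)(C)C)c2cc(OC)c(OCc3ccccc3)c(OC)c2)c(OC)c1 | intermediate
19 | hemiketal: (3aS,4R,6aS)-4-[4-(benzyloxy)-3-methoxyphenyl]-1-aryl-tetrahydro-1H-furo[3,4-c]furan-1-ol, aryl = the side-chain-bearing 3,5-dimethoxyphenyl of 17, hemiketal carbon undefined | COc1cc([C@@H]2OC[C@@H]3[C@H]2COC3(O)c2cc(OC)c(O[C@H](CO[Si](C)(C)C(C)(C)C)[C@H](O[Si](C)(C)C(C)(C)C)c3cc(OC)c(OCc4ccccc4)c(OC)c3)c(OC)c2)ccc1OCc1ccccc1 | intermediate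
20 | fully protected furofuran, (1S,3aS,4R,6aS) core with the guaiacyl aryl exo and the syringyl aryl endo, bis-TBS and bis-benzyl protected | COc1cc([C@@H]2OC[C@@H]3[C@H]2CO[C@@H]3c2cc(OC)c(O[C@H](CO[Si](C)(C)C(C)(C)C)[C@H](O[Si](C)(C)C(C)(C)C)c3cc(OC)c(OCc4ccccc4)c(OC)c3)c(OC)c2)ccc1OCc1ccccc1 | intermediate
21 | (1R,2R)-1-[4-(benzyloxy)-3,5-dimethoxyphenyl]-2-{4-[(1S,3aS,4R,6aS)-4-[4-(benzyloxy)-3-methoxyphenyl]tetrahydro-1H,3H-furo[3,4-c]furan-1-yl]-2,6-dimethoxyphenoxy}propane-1,3-diol | COc1cc([C@@H]2OC[C@@H]3[C@H]2CO[C@@H]3c2cc(OC)c(O[C@H](CO)[C@H](O)c3cc(OC)c(OCc4ccccc4)c(OC)c3)c(OC)c2)ccc1OCc1ccccc1 | intermediate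
22 | (1R,2R)-1-(4-hydroxy-3,5-dimethoxyphenyl)-2-{4-[(1S,3aS,4R,6aS)-4-(4-hydroxy-3-methoxyphenyl)tetrahydro-1H,3H-furo[3,4-c]furan-1-yl]-2,6-dimethoxyphenoxy}propane-1,3-diol | COc1cc([C@@H]2OC[C@@H]3[C@H]2CO[C@@H]3c2cc(OC)c(O[C@H](CO)[C@H](O)c3cc(OC)c(O)c(OC)c3)c(OC)c2)ccc1O | target

Total step count: 12. Longest linear sequence: 8 steps (steps 1, 2, 3, 4, 9, 10, 11, 12; the side-chain branch through steps 5–8 is equally long).

Steps most likely to fail

Step 2 (key step). The ylide may collapse to the aryl oxirane or dimerise before it is trapped, and the cycloaddition may show incomplete regio- or exo-selectivity. Fallback (known tandem conjugate addition–aldol chemistry of menthyloxybutenolides), setting out from 1 and returning at 9: 1,3-dithiane is lithiated (n-BuLi, THF, −78 °C) and added to the enantiomeric butenolide (5S)-5-(d-menthyloxy)furan-2(5H)-one F1, anti to the acetal substituent. The resulting lithium enolate F2 is trapped with aldehyde 1 to give the 3,4-trans aldol lactone F3. LiAlH4 opens the lactone acetal to the triol F4. Camphorsulfonic acid in CH2Cl2 closes the tetrahydrofuran through the benzylic cation, aryl trans to the neighbouring hydroxymethyl group, to give the dithianyl alcohol F5. Dithiane hydrolysis (MeI, CaCO3, aqueous MeCN) gives the aldehyde, which closes onto the cis hydroxymethyl group as the lactol F6, and TPAP/NMO oxidises it to 9. Here the dithiane carbon becomes the lactone carbonyl, so the enantiomeric butenolide is needed and steps 3 and 4 are bypassed.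

Step 4. Oxidation may start at the wrong hydroxymethyl group and give the regioisomeric lactone. Fallback, setting out from 7 and returning at 9, which keeps the two carbons differentiated by the oxidation levels they already have in the cycloadduct: acid methanolysis (TsOH, MeOH, HC(OMe)3) opens the pseudo-ester to the methyl ester dimethyl acetal F7. LiAlH4 reduces only the ester to the hydroxy acetal F8. Aqueous acetic acid closes it to the lactol F6 described above, and TPAP/NMO gives 9.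

Step 10. The Lewis acid may also ionise the side-chain benzylic silyl ether (reduction or loss of configuration at that carbon) in competition with the hemiketal. Fallback, setting out from 9 and returning at 21, which builds the side chain only after the ionic hydrogenation: phenol 10 is silylated (TBSCl, imidazole) to tert-butyl(4-bromo-2,6-dimethoxyphenoxy)dimethylsilane F9. Bromine–lithium exchange gives the aryllithium F10, which adds to 9 to give the simple hemiketal F11. Et3SiH/BF3·OEt2 at −78 °C gives the endo-aryl furofuran silyl ether F12, and TBAF frees the phenol F13. Alkylation with 11 (K2CO3, NaI, acetone) gives the aryloxyacetyl imide F14. Its dibutylboron enolate F15 undergoes the Evans syn-aldol reaction with 13 to give the aldol imide F16, and LiBH4 then gives diol 21.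

Further compounds
F1 | step 2 | (5S)-5-{[(1S,2R,5S)-5-methyl-2-(propan-2-yl)cyclohexyl]oxy}furan-2(5H)-one | O=C1C=C[C@@H](O[C@H]2C[C@@H](C)CC[C@@H]2C(C)C)O1
F2 | step 2 | lithium enolate of 4,5-trans-4-(1,3-dithian-2-yl)-5-(d-menthyloxy)dihydrofuran-2(3H)-one | [Li]OC1=C[C@H](C2SCCCS2)[C@@H](O[C@H]2C[C@@H](C)CC[C@@H]2C(C)C)O1
F3 | step 2 | 3,4-trans-4,5-trans-3-{[4-(benzyloxy)-3-methoxyphenyl](hydroxy)methyl}-4-(1,3-dithian-2-yl)-5-(d-menthyloxy)dihydrofuran-2(3H)-one, carbinol centre as formed | O=C1O[C@H](O[C@H]2C[C@@H](C)CC[C@@H]2C(C)C)[C@@H](C2SCCCS2)[C@@H]1C(O)c1ccc(OCc2ccccc2)c(OC)c1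
F4 | step 2 | 2-{[4-(benzyloxy)-3-methoxyphenyl](hydroxy)methyl}-3-(1,3-dithian-2-yl)butane-1,4-diol, chain centres as in the SMILES, carbinol centre as formed | OC[C@@H](C(O)c1ccc(OCc2ccccc2)c(OC)c1)[C@@H](CO)C1SCCCS1
F5 | step 2 | {(2R,3S,4S)-2-[4-(benzyloxy)-3-methoxyphenyl]-4-(1,3-dithian-2-yl)oxolan-3-yl}methanol | COc1cc([C@@H]2OC[C@@H](C3SCCCS3)[C@H]2CO)ccc1OCc1ccccc1
F6 | step 2 | (3aS,4R,6aS)-4-[4-(benzyloxy)-3-methoxyphenyl]tetrahydro-1H-furo[3,4-c]furan-1-ol (lactol, anomer mixture) | COc1cc([C@@H]2OC[C@@H]3[C@H]2COC3O)ccc1OCc1ccccc1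
F7 | step 4 | methyl (2R,3R,4S)-2-[4-(benzyloxy)-3-methoxyphenyl]-4-(dimethoxymethyl)oxolane-3-carboxylate | COc1cc([C@@H]2OC[C@@H](C(OC)OC)[C@H]2C(=O)OC)ccc1OCc1ccccc1
F8 | step 4 | {(2R,3S,4S)-2-[4-(benzyloxy)-3-methoxyphenyl]-4-(dimethoxymethyl)oxolan-3-yl}methanol | COc1cc([C@@H]2OC[C@@H](C(OC)OC)[C@H]2CO)ccc1OCc1ccccc1
F9 | step 10 | tert-butyl(4-bromo-2,6-dimethoxyphenoxy)dimethylsilane | COc1cc(Br)cc(OC)c1O[Si](C)(C)C(C)(C)C
F10 | step 10 | [4-{[tert-butyl(dimethyl)silyl]oxy}-3,5-dimethoxyphenyl]lithium | [Li]c1cc(OC)c(O[Si](C)(C)C(C)(C)C)c(OC)c1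
F11 | step 10 | (3aS,4R,6aS)-4-[4-(benzyloxy)-3-methoxyphenyl]-1-(4-{[tert-butyl(dimethyl)silyl]oxy}-3,5-dimethoxyphenyl)tetrahydro-1H-furo[3,4-c]furan-1-ol, hemiketal carbon undefined | COc1cc([C@@H]2OC[C@@H]3[C@H]2COC3(O)c2cc(OC)c(O[Si](C)(C)C(C)(C)C)c(OC)c2)ccc1OCc1ccccc1
F12 | step 10 | {4-[(1S,3aS,4R,6aS)-4-[4-(benzyloxy)-3-methoxyphenyl]tetrahydro-1H,3H-furo[3,4-c]furan-1-yl]-2,6-dimethoxyphenoxy}(tert-butyl)dimethylsilane | COc1cc([C@@H]2OC[C@@H]3[C@H]2CO[C@@H]3c2cc(OC)c(O[Si](C)(C)C(C)(C)C)c(OC)c2)ccc1OCc1ccccc1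
F13 | step 10 | 4-[(1S,3aS,4R,6aS)-4-[4-(benzyloxy)-3-methoxyphenyl]tetrahydro-1H,3H-furo[3,4-c]furan-1-yl]-2,6-dimethoxyphenol | COc1cc([C@@H]2OC[C@@H]3[C@H]2CO[C@@H]3c2cc(OC)c(O)c(OC)c2)ccc1OCc1ccccc1
F14 | step 10 | (4S)-4-benzyl-3-({4-[(1S,3aS,4R,6aS)-4-[4-(benzyloxy)-3-methoxyphenyl]tetrahydro-1H,3H-furo[3,4-c]furan-1-yl]-2,6-dimethoxyphenoxy}acetyl)-1,3-oxazolidin-2-one | COc1cc([C@@H]2OC[C@@H]3[C@H]2CO[C@@H]3c2cc(OC)c(OCC(=O)N4[C@@H](Cc5ccccc5)COC4=O)c(OC)c2)ccc1OCc1ccccc1
F15 | step 10 | (Z)-dibutylboron enolate of F14 | COc1cc([C@@H]2OC[C@@H]3[C@H]2CO[C@@H]3c2cc(OC)c(O/C=C(\OB(CCCC)CCCC)N4[C@@H](Cc5ccccc5)COC4=O)c(OC)c2)ccc1OCc1ccccc1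
F16 | step 10 | (4S)-4-benzyl-3-[(2S,3R)-3-[4-(benzyloxy)-3,5-dimethoxyphenyl]-2-{4-[(1S,3aS,4R,6aS)-4-[4-(benzyloxy)-3-methoxyphenyl]tetrahydro-1H,3H-furo[3,4-c]furan-1-yl]-2,6-dimethoxyphenoxy}-3-hydroxypropanoyl]-1,3-oxazolidin-2-one | COc1cc([C@@H]2OC[C@@H]3[C@H]2CO[C@@H]3c2cc(OC)c(O[C@H](C(=O)N4[C@@H](Cc5ccccc5)COC4=O)[C@H](O)c4cc(OC)c(OCc5ccccc5)c(OC)c4)c(OC)c2)ccc1OCc1ccccc1
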